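## The problem

The target is a twelve-carbon chain, numbered from the lactone carbonyl C1 to the methyl group C12, that carries a 5,6-dihydro-2H-pyran-2-one (C1–C5, ring oxygen on C5), a free hydroxyl at C6, a 2,5-disubstituted oxolane (C7–C10) and a C11 carbinol esterified with (Z)-4-methoxycinnamic acid. Its five stereocentres are 5R, 6S, 7R, 10S and 11S: C6/C7 and C10/C11 are threo, the oxolane is 2,5-cis and C5/C6 is erythro (anti). C5 lies next to an oxygenated stereocentre and can be set from C6 by 1,2-induction, whereas C6, C7, C10 and C11 face each other across the ring and are best made together rather than one from another. The Z-cinnamate is isomerised by light and nucleophilic catalysts and destroyed by hydride reagents and hydrogenation, and the unsaturated lactone is a Michael acceptor that opens under base, so both must arrive after all reductions. Three secondary oxygens (O5, O6, O11) end in three different states (lactone, free hydroxyl, cinnamate) and must be told apart. The enabling feature is that the C6–C11 segment (carbinol, cis-oxolane, carbinol, threo on both flanks) is mirror-symmetric apart from what hangs on C5 and C12. It therefore maps onto a meso compound whose ring oxygen and two carbinol oxygens can be delivered to a symmetric E,E-1,5-diene by a single oxidant. The price is a desymmetrisation that fixes the absolute configuration and distinguishes the C5 end from the C12 end.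

## Retrosynthesis

**Lactone (24 ⇒ 23 ⇒ 22 ⇒ 21).** The last operation frees O6 (23 → 24). In 23 the C2=C3 bond is cut by ring-closing metathesis and the O5–C1 bond by acylation, leading through acrylate 22 to homoallylic alcohol 21. The neighbouring option, a Z-selective olefination at C3 followed by lactonisation, needs a chain already extended to C3 and a basic step next to the base-sensitive C5–O bond. Metathesis is neutral, gets the Z-alkene from the ring, and should leave a conjugated 1,2-disubstituted cinnamate alone. The forward steps must only avoid base strong enough to move the silyl group from O6 to O5.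

**C4–C5 (21 ⇒ 20).** Cutting C4–C5 gives aldehyde 20 and an allyl nucleophile. C5 is the one stereocentre outside the symmetric core, and an α-silyloxy aldehyde is a substrate class in which Felkin–Anh induction (anti) is dependable. The target is 5,6-anti, so substrate and a chiral allylborane can be matched. A cut at C5–C6 would break into the symmetric core. The forward reaction must deliver allyl to the Re face of C5 without epimerising C6.

**Cinnamate and the C5 oxidation level (20 ⇒ 19 ⇒ 14 + 18).** Aldehyde 20 comes from bis(silyl ether) 19 by oxidative cleavage of the primary silyl ether alone. The O11–acyl bond is cut here, giving alcohol 14 and acid 18. In 14, O11 is the only free hydroxyl, every hydride step lies behind it and O5 does not yet exist, so O11 needs no protecting group of its own. Esterification at the very end would instead need a second orthogonal group on O11, carried through five steps and removed beside the lactone. In return the Z-double bond must survive five mild steps. Acid 18 is cut at its C=C bond into aldehyde 15 and phosphonate 16, through ester 17.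

**C12 (14 ⇒ 12 ⇒ 11 ⇒ 10).** The C12 methyl group is the ester carbon at its lowest oxidation level. The C12–O bond is cut, leading back to tosylate 12 (reduced through epoxide 13), diol 11 and acetoxy ester 10. The C11–O bond is never broken, so C11 keeps the configuration from the key step. This deoxygenation costs three steps more than a diene with a methyl terminus would, but it keeps the key-step precursor symmetric. The forward steps need only hydride-stable protection on O5 and O6.

**Telling the ends apart (10 ⇒ 9 ⇒ 8).** In 8 the two ester groups differ only in their α-oxygen: a free hydroxyl at C6, an acetate at C11. A hydroxyl-directed borane reduction touches only the C5 ester (9). The diol is capped as two triethylsilyl ethers (10), chosen because the primary one can later be oxidised directly to the aldehyde. Placing the free hydroxyl on the C6 arm is what keeps the sequence short: the O11 acetate is a marker that disappears in the same hydride step that reduces C12.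

**Desymmetrisation (8 ⇒ 7 ⇒ 6).** Monoacetate 8 is one enantiomer derived from meso diol 6, whose two carbinols are enantiotopic and are distinguished by a lipase. Hydrolysis of meso diacetate 7 is chosen over acetylation of 6 because the enzyme is expected to act at the S-configured carbinol (C6), and it is the C6 hydroxyl that must be free in 8. The cost is one acetylation step. The two modes are complementary: an enzyme of opposite preference would give 8 from 6 by direct acetylation, so either sense can be used. No stereocentre is formed, but the absolute configuration of all four is fixed here.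

**Oxolane core (6 ⇒ 4).** The ring bonds O–C7 and O–C10 and the carbinol bonds C6–O and C11–O are cut together, which returns the achiral diene 4. Stepwise ring constructions (an ether bond by substitution, or a ring closed by metathesis) need the stereocentres in place beforehand. This cut removes one ring, four stereocentres and four C–O bonds in one step. It asks for cis ring closure and threo addition on both flanks, but only relative control, since 6 is meso.

**Diene (4 ⇒ 1 + 2).** The two C=C bonds of 4 are cut by double cross-metathesis into diene 1 and two molecules of acrylate 2; the mono-adduct 3 is passed through without isolation. A double Wittig reaction on a four-carbon dialdehyde is the neighbour, but metathesis uses two bulk chemicals and gives the E,E isomer under thermodynamic control.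

## Roads not taken

Alternative 1: The O–C7 bond of a 2,5-dihydrofuran is cut. In the forward step AuCl3 activates the allene of α-hydroxyallene A1, and the C10 hydroxyl adds to C7 in a 5-endo cyclisation. The allene axis becomes the C7 stereocentre of cis-dihydrofuran A2.
- Merits: the step is catalytic and neutral, and the axis-to-centre transfer is stereospecific. A2 already holds C5 from the chiral pool, so no late allylation is needed and no enzyme decides the absolute configuration. In these two respects it is better than the chosen plan.
- Weak points: A1 contains five stereo-elements (C11, C10, the axis, C6, C5), each installed separately. The axis usually comes from an anti-SN2' substitution of a propargylic derivative, which needs one more defined centre that is then consumed. The C8=C9 alkene of A2 must be saturated in the presence of a benzylic ether. Three protecting groups must be removed in order, and the C4 silyl ether still has to be taken to the lactone by a Z-selective olefination.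
- Comparison: the chosen plan sets four stereocentres and the ring in one step from an achiral diene that is itself one step from bulk chemicals. It pays with a desymmetrisation and a deoxygenation at C12.

Alternative 2: The O–C10 ring bond and the C10–H bond are cut. In the forward step Et3SiH and BF3·OEt2 convert hydroxy ketone A3 (open form and both hemiketal anomers) through one cyclic oxocarbenium ion into cis-oxolane A4.
- Merits: the step is stereoconvergent and well precedented for 2,5-cis oxolanes. The fragments can be joined by ordinary carbonyl chemistry, and every other stereocentre, C5 included, comes from the chiral pool. On certainty of absolute configuration this road is better.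
- Weak points: the oxocarbenium carbon C10 carries the C11 ether, so the Lewis acid acts next to a 4-methoxybenzyl ether and an acetonide, both acid-labile. The cis preference depends on this α-oxygenated side chain. A3 needs two chiral-pool fragments, their coupling and a redox adjustment. A4 still needs the pivalate taken to an aldehyde and a Z-olefination to build the lactone.
- Comparison: the chosen plan has fewer protecting-group operations on the core and makes the core in two steps. It depends on an enzyme and must set C5 late by allylation.

Alternative 3: The C8=C9 bond of a 2,5-dihydrofuran is cut. In the forward step the second-generation Grubbs catalyst, (H2IMes)(PCy3)Cl2Ru=CHPh, joins the two vinyl groups of di(sec-allyl) ether A5 and releases ethylene to give cis-dihydrofuran A6.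
- Merits: ring-closing metathesis to a five-membered ring is about as reliable as a step can be. The cis relationship is fixed before closure by the configurations at C7 and C10, so the key step carries no stereochemical risk. It is safer than a permanganate cyclisation.
- Weak points: the difficulty moves to making A5, an ether between two hindered secondary allylic carbons. Direct substitution there is prone to elimination and SN2' scrambling, and stereospecific detours add steps. The ring alkene of A6 must afterwards be saturated beside a benzylic ether. All five stereocentres are again installed one at a time.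
- Comparison: the chosen plan sets against the safer ring closure its much shorter access to the stereodefined core, at the cost of a key step that is more sensitive to conditions.

Key step: step 2

Assumption: the lipase is taken to follow the usual size rule for secondary alcohols (CO2Me as the medium, the oxolanyl residue as the large substituent), so that in 7 it hydrolyses the acetate on the S-configured carbinol carbon, which is C6 of the target.

## Route

Step 1
Reactants: 1 1,5-hexadiene; 2 methyl acrylate (two molecules are incorporated)
Product: 4 dimethyl (2E,6E)-octa-2,6-dienedioate, via methyl (2E)-hepta-2,6-dienoate 3 (not isolated)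
Conditions: second-generation Hoveyda–Grubbs catalyst (H2IMes)Cl2Ru(=CH-C6H4-2-OiPr) (2 mol %), methyl acrylate (6 equiv), CH2Cl2, 40 °C
Reagents that add atoms: methyl acrylate (second molecule), C=CC(=O)OC
Why: Double olefin cross-metathesis: each terminal alkene of 1 pairs in turn with one molecule of the electron-poor acrylate, which does not homodimerise readily, so that mono-adduct 3 is carried on to 4 in the same flask by the excess of 2. The conjugated product forms as the thermodynamically favoured E isomer at both ends, with loss of two molecules of ethylene.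

Step 2
Reactants: 4 dimethyl (2E,6E)-octa-2,6-dienedioate
Product: 6 dimethyl (2R,2'S)-2,2'-[(2S,5R)-oxolane-2,5-diyl]bis(2-hydroxyacetate) (meso), via cyclic pentavalent-manganese diester 5 (not isolated)
Conditions: KMnO4 (1.4 equiv), AcOH (3 equiv), acetone/H2O, −30 → −10 °C
Reagents that add atoms: potassium permanganate, [K+].[O-][Mn](=O)(=O)=O
Why: Permanganate oxidative cyclisation of a 1,5-diene, the closest known reaction type being the conversion of 1,5-dienoates into cis-2,5-bis(hydroxyalkyl)oxolanes. Heptavalent manganese adds by a suprafacial [3+2] cycloaddition to one enoate (the two are equivalent, and enoates are the alkenes permanganate attacks best) to give the cyclic pentavalent manganese diester 5. In 5 the metal is held on O7, and an O7–Mn=O unit (after one-electron oxidation by further permanganate to the hexavalent level, as is generally assumed) adds across the second alkene in a second suprafacial [3+2] step that forms O7–C10 and O–C11, closing the oxolane in a 5-exo mode through a bicyclic transition state. Because O7 and the oxygen that becomes O11 are delivered by the same metal centre, still bound on the face of C7 from which O7 came, the ring can only be cis. Each addition is suprafacial on an E-alkene, so C6/C7 (first addition) and C10/C11 (second addition) are both threo. The product is meso, so only relative control is needed and both enantiomers of 5 converge on 6. The step needs ring closure to outrun hydrolysis of 5 to an open-chain diol and the α-hydroxy esters to escape further oxidation; the 1,5-spacing, the weakly acidic medium and the low temperature should secure this. Aqueous work-up releases the diol and MnO2.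

Step 3
Reactants: 6 dimethyl (2R,2'S)-2,2'-[(2S,5R)-oxolane-2,5-diyl]bis(2-hydroxyacetate)
Product: 7 dimethyl (2R,2'S)-2,2'-[(2S,5R)-oxolane-2,5-diyl]bis(2-acetoxyacetate) (meso)
Conditions: Ac2O (2.5 equiv), pyridine, DMAP (cat.), CH2Cl2, 0 °C → rt
Reagents that add atoms: acetic anhydride, CC(=O)OC(C)=O
Why: DMAP-catalysed acetylation of both secondary hydroxyls; no stereocentre is touched and the symmetric product is a single meso compound.

Step 4
Reactants: 7 dimethyl (2R,2'S)-2,2'-[(2S,5R)-oxolane-2,5-diyl]bis(2-acetoxyacetate)
Product: 8 methyl (2R)-2-acetoxy-2-[(2S,5R)-5-[(1S)-1-hydroxy-2-methoxy-2-oxoethyl]oxolan-2-yl]acetate (O11 acetate, free C6 hydroxyl)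
Conditions: lipase from Burkholderia cepacia (immobilised), phosphate buffer pH 7/acetone (9:1), 30 °C, stopped near one equivalent of acetate released
Reagents that add atoms: none
Why: Lipase-catalysed hydrolysis that distinguishes the two enantiotopic acetates of a meso diacetate; by the size rule the acetate on the S carbinol (C6) should be cleaved. No stereocentre is formed, but the absolute configuration of C6, C7, C10 and C11 is fixed here. The minor monoacetate still carries the fast-reacting acetate and should be hydrolysed on to 6, which raises the enantiomeric purity of 8 and returns material to step 3.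

Step 5
Reactants: 8 methyl (2R)-2-acetoxy-2-[(2S,5R)-5-[(1S)-1-hydroxy-2-methoxy-2-oxoethyl]oxolan-2-yl]acetate
Product: 9 methyl (2R)-2-acetoxy-2-[(2S,5R)-5-[(1R)-1,2-dihydroxyethyl]oxolan-2-yl]acetate
Conditions: BH3·SMe2 (1.1 equiv), NaBH4 (5 mol %), THF, 0 °C → rt; then MeOH
Reagents that add atoms: none
Why: Hydroxyl-directed chemoselective reduction of an α-hydroxy ester: the C6 hydroxyl binds borane and, with catalytic NaBH4, hydride is delivered intramolecularly to the neighbouring C5 ester, while the acetoxy ester has no free hydroxyl and should react far more slowly. No stereocentre is affected (the descriptor at C6 changes only because the priorities change).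

Step 6
Reactants: 9 methyl (2R)-2-acetoxy-2-[(2S,5R)-5-[(1R)-1,2-dihydroxyethyl]oxolan-2-yl]acetate
Product: 10 methyl (2R)-2-acetoxy-2-[(2S,5R)-5-[(1R)-1,2-bis(triethylsilyloxy)ethyl]oxolan-2-yl]acetate
Conditions: Et3SiCl (2.4 equiv), imidazole, DMAP (cat.), CH2Cl2, 0 °C → rt
Reagents that add atoms: chlorotriethylsilane, CC[Si](Cl)(CC)CC
Why: Standard silylation of a primary and a secondary hydroxyl; the acetate and the methyl ester are inert to imidazole at this temperature.

Step 7
Reactants: 10 methyl (2R)-2-acetoxy-2-[(2S,5R)-5-[(1R)-1,2-bis(triethylsilyloxy)ethyl]oxolan-2-yl]acetate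
Product: 11 (1S)-1-[(2S,5R)-5-[(1R)-1,2-bis(triethylsilyloxy)ethyl]oxolan-2-yl]ethane-1,2-diol
Conditions: LiAlH4, THF, 0 °C
Reagents that add atoms: none
Why: Hydride reduction of the methyl ester to the C12 alcohol with concurrent cleavage of the O11 acetate; the silyl ethers are stable to LiAlH4 at 0 °C and C11 is not epimerised.

Step 8
Reactants: 11 (1S)-1-[(2S,5R)-5-[(1R)-1,2-bis(triethylsilyloxy)ethyl]oxolan-2-yl]ethane-1,2-diol
Product: 12 (2S)-2-[(2S,5R)-5-[(1R)-1,2-bis(triethylsilyloxy)ethyl]oxolan-2-yl]-2-hydroxyethyl 4-methylbenzenesulfonate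
Conditions: TsCl (1.05 equiv), Et3N, Bu2SnO (2 mol %), CH2Cl2, 0 °C → rt
Reagents that add atoms: 4-methylbenzenesulfonyl chloride, Cc1ccc(cc1)S(=O)(=O)Cl
Why: Tin-catalysed regioselective sulfonylation of a 1,2-diol; the dibutylstannylene acetal activates the primary oxygen, so only O12 is tosylated.

Step 9
Reactants: 12 (2S)-2-[(2S,5R)-5-[(1R)-1,2-bis(triethylsilyloxy)ethyl]oxolan-2-yl]-2-hydroxyethyl 4-methylbenzenesulfonate
Product: 14 (1S)-1-[(2S,5R)-5-[(1R)-1,2-bis(triethylsilyloxy)ethyl]oxolan-2-yl]ethan-1-ol, via terminal epoxide 13 (not isolated)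
Conditions: LiBHEt3 (2.5 equiv), THF, 0 °C → rt
Reagents that add atoms: none
Why: Hydride reduction of a β-hydroxy tosylate: the C11 alkoxide displaces the neighbouring tosylate to give epoxide 13, which hydride opens at the unhindered C12 in an SN2 reduction (direct hydride displacement of the primary tosylate would lead to the same product). The C11–O bond is never broken, so C11 keeps its configuration and C12 becomes the methyl group.

Step 10
Reactants: 15 4-methoxybenzaldehyde; 16 ethyl 2-(diphenoxyphosphoryl)acetate
Product: 17 ethyl (2Z)-3-(4-methoxyphenyl)prop-2-enoate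
Conditions: NaH, THF, −78 → 0 °C
Reagents that add atoms: none
Why: Ando variant of the Horner–Wadsworth–Emmons olefination; the electron-poor diaryl phosphonate makes elimination from the kinetically formed adduct fast and irreversible, which favours the Z-cinnamate. Any E isomer is removed by chromatography.

Step 11
Reactants: 17 ethyl (2Z)-3-(4-methoxyphenyl)prop-2-enoate
Product: 18 (2Z)-3-(4-methoxyphenyl)prop-2-enoic acid
Conditions: LiOH, THF/H2O, 0 °C → rt, dark; then 1 M HCl to pH 3
Reagents that add atoms: lithium hydroxide, [Li+].[OH-]
Why: Saponification of the ethyl ester; hydroxide attacks the carbonyl group and not the electron-rich β-carbon, so the Z geometry should be retained if light is excluded.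

Step 12
Reactants: 14 (1S)-1-[(2S,5R)-5-[(1R)-1,2-bis(triethylsilyloxy)ethyl]oxolan-2-yl]ethan-1-ol; 18 (2Z)-3-(4-methoxyphenyl)prop-2-enoic acid
Product: 19 (1S)-1-[(2S,5R)-5-[(1R)-1,2-bis(triethylsilyloxy)ethyl]oxolan-2-yl]ethyl (2Z)-3-(4-methoxyphenyl)prop-2-enoate
Conditions: EDC·HCl, DMAP (0.1 equiv), CH2Cl2, 0 °C → rt, dark
Reagents that add atoms: none
Why: Steglich esterification of the only free hydroxyl; low temperature, little DMAP and exclusion of light limit Z to E isomerisation of the activated acyl group. The C11–O bond is not involved, so C11 is acylated with retention.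

Step 13
Reactants: 19 (1S)-1-[(2S,5R)-5-[(1R)-1,2-bis(triethylsilyloxy)ethyl]oxolan-2-yl]ethyl (2Z)-3-(4-methoxyphenyl)prop-2-enoate
Product: 20 (1S)-1-[(2S,5R)-5-[(1S)-2-oxo-1-(triethylsilyloxy)ethyl]oxolan-2-yl]ethyl (2Z)-3-(4-methoxyphenyl)prop-2-enoate
Conditions: (COCl)2, DMSO, CH2Cl2, −78 → −30 °C; then Et3N, −78 → 0 °C
Reagents that add atoms: none
Why: Swern oxidation with in situ cleavage of a primary triethylsilyl ether; chlorodimethylsulfonium chloride attacks the unhindered primary silyl ether oxygen, releases Et3SiCl and forms the alkoxysulfonium ion, which Et3N converts into the aldehyde. The hindered secondary silyl ether on O6 should be untouched, and the aldehyde is used crude to avoid epimerisation at C6.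

Step 14
Reactants: 20 (1S)-1-[(2S,5R)-5-[(1S)-2-oxo-1-(triethylsilyloxy)ethyl]oxolan-2-yl]ethyl (2Z)-3-(4-methoxyphenyl)prop-2-enoate
Product: 21 (1S)-1-[(2S,5R)-5-[(1R,2R)-2-hydroxy-1-(triethylsilyloxy)pent-4-en-1-yl]oxolan-2-yl]ethyl (2Z)-3-(4-methoxyphenyl)prop-2-enoate
Conditions: (+)-Ipc2B(allyl) (from (−)-α-pinene, salt-free), Et2O, −78 °C; then H2O2, pH 7 phosphate buffer, MeOH, 0 °C
Reagents that add atoms: (+)-B-allyldiisopinocampheylborane, C=CCB([C@H]1C[C@H]2C[C@@H]([C@@H]1C)C2(C)C)[C@H]1C[C@H]2C[C@@H]([C@@H]1C)C2(C)C
Why: Brown allylboration through a chair six-membered transition state; the reagent derived from (−)-α-pinene should deliver allyl to the Re face of the aldehyde, which is also the face favoured by the Felkin–Anh model for the α-silyloxy group at C6 (matched pair), giving 5R, anti to O6. Buffered peroxide work-up frees the alcohol without exposing the esters or the silyl ether to strong base.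

Step 15
Reactants: 21 (1S)-1-[(2S,5R)-5-[(1R,2R)-2-hydroxy-1-(triethylsilyloxy)pent-4-en-1-yl]oxolan-2-yl]ethyl (2Z)-3-(4-methoxyphenyl)prop-2-enoate
Product: 22 (1S)-1-[(2S,5R)-5-[(1S,2R)-2-(prop-2-enoyloxy)-1-(triethylsilyloxy)pent-4-en-1-yl]oxolan-2-yl]ethyl (2Z)-3-(4-methoxyphenyl)prop-2-enoate
Conditions: acryloyl chloride, iPr2NEt, DMAP (cat.), CH2Cl2, −20 → 0 °C
Reagents that add atoms: acryloyl chloride, C=CC(=O)Cl
Why: Acylation of the secondary C5 hydroxyl with an acid chloride under amine base, kept cold to avoid acrylate polymerisation and silyl migration from O6 to O5. The change of descriptor at C6 is a priority change only.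

Step 16
Reactants: 22 (1S)-1-[(2S,5R)-5-[(1S,2R)-2-(prop-2-enoyloxy)-1-(triethylsilyloxy)pent-4-en-1-yl]oxolan-2-yl]ethyl (2Z)-3-(4-methoxyphenyl)prop-2-enoate
Product: 23 (1S)-1-[(2S,5R)-5-[(S)-[(2R)-6-oxo-3,6-dihydro-2H-pyran-2-yl](triethylsilyloxy)methyl]oxolan-2-yl]ethyl (2Z)-3-(4-methoxyphenyl)prop-2-enoate
Conditions: second-generation Grubbs catalyst (H2IMes)(PCy3)Cl2Ru=CHPh (5 mol %), CH2Cl2 (3 mM), 40 °C
Reagents that add atoms: none
Why: Ring-closing metathesis; the ruthenium carbene forms at the terminal alkene and closes onto the acrylate to give the six-membered unsaturated lactone, the ring enforcing the Z geometry of C2=C3. The conjugated 1,2-disubstituted cinnamate alkene is too hindered and electron-poor to take part, and high dilution suppresses dimerisation.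

Step 17
Reactants: 23 (1S)-1-[(2S,5R)-5-[(S)-[(2R)-6-oxo-3,6-dihydro-2H-pyran-2-yl](triethylsilyloxy)methyl]oxolan-2-yl]ethyl (2Z)-3-(4-methoxyphenyl)prop-2-enoate
Product: 24 (1S)-1-[(2S,5R)-5-[(S)-hydroxy[(2R)-6-oxo-3,6-dihydro-2H-pyran-2-yl]methyl]oxolan-2-yl]ethyl (2Z)-3-(4-methoxyphenyl)prop-2-enoate (CNP0080290.1)
Conditions: HF·pyridine, pyridine, THF, 0 °C → rt
Reagents that add atoms: none
Why: Fluoride cleavage of the secondary triethylsilyl ether under buffered, weakly acidic conditions that should leave the unsaturated lactone and the Z-cinnamate untouched; basic fluoride sources are avoided because of the base-sensitive lactone.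

## Compound list

1 | 1,5-hexadiene | C=CCCC=C | starting material
2 | methyl acrylate | C=CC(=O)OC | starting material
3 | methyl (2E)-hepta-2,6-dienoate (mono cross-metathesis adduct, not isolated) | C=CCC/C=C/C(=O)OC | intermediate
4 | dimethyl (2E,6E)-octa-2,6-dienedioate | COC(=O)/C=C/CC/C=C/C(=O)OC | intermediate
5 | cyclic pentavalent-manganese diester across one enoate of 4, potassium salt (racemic, one enantiomer drawn) | [K+].[O-][Mn]1(=O)O[C@@H](C(=O)OC)[C@H](CC/C=C/C(=O)OC)O1 | intermediate
6 | dimethyl (2R,2'S)-2,2'-[(2S,5R)-oxolane-2,5-diyl]bis(2-hydroxyacetate), meso, threo-cis-threo (the 2R acetate on ring carbon 2S) | O[C@@H](C(=O)OC)[C@@H]1CC[C@H]([C@H](O)C(=O)OC)O1 | intermediate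
7 | dimethyl (2R,2'S)-2,2'-[(2S,5R)-oxolane-2,5-diyl]bis(2-acetoxyacetate), meso | CC(=O)O[C@@H](C(=O)OC)[C@@H]1CC[C@H]([C@H](OC(C)=O)C(=O)OC)O1 | intermediate
8 | methyl (2R)-2-acetoxy-2-[(2S,5R)-5-[(1S)-1-hydroxy-2-methoxy-2-oxoethyl]oxolan-2-yl]acetate | CC(=O)O[C@@H](C(=O)OC)[C@@H]1CC[C@H]([C@H](O)C(=O)OC)O1 | intermediate
9 | methyl (2R)-2-acetoxy-2-[(2S,5R)-5-[(1R)-1,2-dihydroxyethyl]oxolan-2-yl]acetate | CC(=O)O[C@@H](C(=O)OC)[C@@H]1CC[C@H]([C@H](O)CO)O1 | intermediate
10 | methyl (2R)-2-acetoxy-2-[(2S,5R)-5-[(1R)-1,2-bis(triethylsilyloxy)ethyl]oxolan-2-yl]acetate | CC(=O)O[C@@H](C(=O)OC)[C@@H]1CC[C@H]([C@H](O[Si](CC)(CC)CC)CO[Si](CC)(CC)CC)O1 | intermediate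
11 | (1S)-1-[(2S,5R)-5-[(1R)-1,2-bis(triethylsilyloxy)ethyl]oxolan-2-yl]ethane-1,2-diol | O[C@@H](CO)[C@@H]1CC[C@H]([C@H](O[Si](CC)(CC)CC)CO[Si](CC)(CC)CC)O1 | intermediate
12 | (2S)-2-[(2S,5R)-5-[(1R)-1,2-bis(triethylsilyloxy)ethyl]oxolan-2-yl]-2-hydroxyethyl 4-methylbenzenesulfonate | O[C@@H](COS(=O)(=O)c1ccc(C)cc1)[C@@H]2CC[C@H]([C@H](O[Si](CC)(CC)CC)CO[Si](CC)(CC)CC)O2 | intermediate
13 | (2S,5R)-2-[(2S)-oxiran-2-yl]-5-[(1R)-1,2-bis(triethylsilyloxy)ethyl]oxolane (terminal epoxide, not isolated) | C1O[C@@H]1[C@@H]2CC[C@H]([C@H](O[Si](CC)(CC)CC)CO[Si](CC)(CC)CC)O2 | intermediate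
14 | (1S)-1-[(2S,5R)-5-[(1R)-1,2-bis(triethylsilyloxy)ethyl]oxolan-2-yl]ethan-1-ol | O[C@@H](C)[C@@H]1CC[C@H]([C@H](O[Si](CC)(CC)CC)CO[Si](CC)(CC)CC)O1 | intermediate
15 | 4-methoxybenzaldehyde | COc1ccc(C=O)cc1 | starting material
16 | ethyl 2-(diphenoxyphosphoryl)acetate | CCOC(=O)CP(=O)(Oc1ccccc1)Oc1ccccc1 | starting material
17 | ethyl (2Z)-3-(4-methoxyphenyl)prop-2-enoate | CCOC(=O)/C=C\c1ccc(OC)cc1 | intermediate
18 | (2Z)-3-(4-methoxyphenyl)prop-2-enoic acid | COc1ccc(/C=C\C(=O)O)cc1 | intermediate
19 | (1S)-1-[(2S,5R)-5-[(1R)-1,2-bis(triethylsilyloxy)ethyl]oxolan-2-yl]ethyl (2Z)-3-(4-methoxyphenyl)prop-2-enoate | COc1ccc(/C=C\C(=O)O[C@@H](C)[C@@H]2CC[C@H]([C@H](O[Si](CC)(CC)CC)CO[Si](CC)(CC)CC)O2)cc1 | intermediate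
20 | (1S)-1-[(2S,5R)-5-[(1S)-2-oxo-1-(triethylsilyloxy)ethyl]oxolan-2-yl]ethyl (2Z)-3-(4-methoxyphenyl)prop-2-enoate | COc1ccc(/C=C\C(=O)O[C@@H](C)[C@@H]2CC[C@H]([C@H](O[Si](CC)(CC)CC)C=O)O2)cc1 | intermediate
21 | (1S)-1-[(2S,5R)-5-[(1R,2R)-2-hydroxy-1-(triethylsilyloxy)pent-4-en-1-yl]oxolan-2-yl]ethyl (2Z)-3-(4-methoxyphenyl)prop-2-enoate | COc1ccc(/C=C\C(=O)O[C@@H](C)[C@@H]2CC[C@H]([C@H](O[Si](CC)(CC)CC)[C@H](O)CC=C)O2)cc1 | intermediate
22 | (1S)-1-[(2S,5R)-5-[(1S,2R)-2-(prop-2-enoyloxy)-1-(triethylsilyloxy)pent-4-en-1-yl]oxolan-2-yl]ethyl (2Z)-3-(4-methoxyphenyl)prop-2-enoate | COc1ccc(/C=C\C(=O)O[C@@H](C)[C@@H]2CC[C@H]([C@H](O[Si](CC)(CC)CC)[C@H](OC(=O)C=C)CC=C)O2)cc1 | intermediate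
23 | (1S)-1-[(2S,5R)-5-[(S)-[(2R)-6-oxo-3,6-dihydro-2H-pyran-2-yl](triethylsilyloxy)methyl]oxolan-2-yl]ethyl (2Z)-3-(4-methoxyphenyl)prop-2-enoate | COc1ccc(/C=C\C(=O)O[C@@H](C)[C@@H]2CC[C@H]([C@H](O[Si](CC)(CC)CC)[C@H]3CC=CC(=O)O3)O2)cc1 | intermediate
24 | (1S)-1-[(2S,5R)-5-[(S)-hydroxy[(2R)-6-oxo-3,6-dihydro-2H-pyran-2-yl]methyl]oxolan-2-yl]ethyl (2Z)-3-(4-methoxyphenyl)prop-2-enoate (5R,6S,7R,10S,11S in chain numbering) | COc1ccc(/C=C\C(=O)O[C@@H](C)[C@@H]2CC[C@H]([C@H](O)[C@H]3CC=CC(=O)O3)O2)cc1 | target

## Step count and least certain steps

Total: 17 steps (15 on the main line, 2 for acid 18). Longest linear sequence: 15 steps (steps 1–9 and 12–17).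

**Step 2 (key step).** The most likely failure is that diester 5 is hydrolysed or oxidised further before it closes the ring, giving open-chain diols, ketols or cleavage products. The second alkene is itself electron-poor and the α-hydroxy ester products are oxidisable. The fallback separates the two oxygen-delivery events; it sets out from 4 and comes back at 6. One alkene of 4 is dihydroxylated (OsO4 cat., N-methylmorpholine N-oxide, acetone/H2O, partial conversion with recovery of 4) to the racemic threo diol dimethyl (2E,6S*,7R*)-6,7-dihydroxyoct-2-enedioate F1. F1 is then cyclised under osmium catalysis (OsO4 cat., Me3NO, camphorsulfonic acid, CH2Cl2). The hexavalent osmium glycolate adds suprafacially across the remaining E-alkene and gives the same cis, threo, threo diol 6 from either enantiomer of F1.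

**Step 4.** The most likely failure is poor discrimination between the two enantiotopic acetates, or competing hydrolysis of the methyl esters in water, because α-acyloxy esters are slow and atypical lipase substrates. The fallback replaces the enzyme by a covalent chiral marker; it sets out from 6 and comes back at 11. Diol 6 is mono-acylated with (S)-2-methoxy-2-phenylacetic acid (1 equiv, DCC, DMAP cat., CH2Cl2, 0 °C), and the two diastereomeric monoesters are separated by chromatography. The monoester acylated on O11, methyl (2R)-2-[(2S)-2-methoxy-2-phenylacetoxy]-2-[(2S,5R)-5-[(1S)-1-hydroxy-2-methoxy-2-oxoethyl]oxolan-2-yl]acetate F2, is carried on. Its diastereomer acylated on O6, methyl (2S)-2-[(2S)-2-methoxy-2-phenylacetoxy]-2-[(2R,5S)-5-[(1R)-1-hydroxy-2-methoxy-2-oxoethyl]oxolan-2-yl]acetate F3, is returned to 6 by K2CO3 in MeOH. F2 is reduced under the conditions of step 5 to the diol methyl (2R)-2-[(2S)-2-methoxy-2-phenylacetoxy]-2-[(2S,5R)-5-[(1R)-1,2-dihydroxyethyl]oxolan-2-yl]acetate F4. F4 is silylated under the conditions of step 6 to methyl (2R)-2-[(2S)-2-methoxy-2-phenylacetoxy]-2-[(2S,5R)-5-[(1R)-1,2-bis(triethylsilyloxy)ethyl]oxolan-2-yl]acetate F5. LiAlH4 (conditions of step 7) then reduces the methyl ester of F5 and removes the chiral acyl group, giving 11.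

**Step 12.** The most likely failure is Z to E isomerisation of the cinnamoyl group while it is activated (reversible addition of DMAP to the β-carbon of the acylpyridinium ion), or slow acylation of the hindered O11. The fallback forms the Z-alkene after the ester bond; it sets out from 14 and comes back at 19. Alcohol 14 is esterified with (diphenoxyphosphoryl)acetic acid (DCC, DMAP cat., CH2Cl2) to (1S)-1-[(2S,5R)-5-[(1R)-1,2-bis(triethylsilyloxy)ethyl]oxolan-2-yl]ethyl 2-(diphenoxyphosphoryl)acetate F6. F6 is deprotonated (NaH, THF, −78 °C) and condensed with aldehyde 15 in a Z-selective Horner–Wadsworth–Emmons reaction to give 19.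

**Step 13.** The most likely failure is unselective or incomplete oxidative cleavage of the silyl ethers (attack on the secondary ether, or partial conversion of the primary one), and epimerisation at C6 of the α-silyloxy aldehyde under Et3N. The fallback separates deprotection from oxidation; it sets out from 19 and comes back at 20. The primary silyl ether is removed selectively (pyridinium p-toluenesulfonate, MeOH/CH2Cl2, 0 °C) to give (1S)-1-[(2S,5R)-5-[(1R)-2-hydroxy-1-(triethylsilyloxy)ethyl]oxolan-2-yl]ethyl (2Z)-3-(4-methoxyphenyl)prop-2-enoate F7. F7 is oxidised under base-free conditions (Dess–Martin periodinane, NaHCO3, CH2Cl2) to 20.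

**Step 14.** The most likely failure is erosion of diastereoselectivity at C5, if the chiral reagent and the substrate do not reinforce each other as planned, or silyl migration from O6 to O5 during the oxidative work-up. The fallback drops reagent control and the boron work-up; it sets out from 20 and comes back at 21 and makes no new compound. Aldehyde 20 is treated with allyltrimethylsilane and BF3·OEt2 in CH2Cl2 at −78 °C (Hosomi–Sakurai allylation through an open transition state). The facial choice then rests on Felkin–Anh control by the C6 silyloxy group alone, which favours the same 5,6-anti product 21.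

## Further compounds

F1 | step 2 | dimethyl (2E,6S*,7R*)-6,7-dihydroxyoct-2-enedioate (racemic threo diol, one enantiomer drawn) | O[C@@H](C(=O)OC)[C@@H](O)CC/C=C/C(=O)OC
F2 | step 4 | methyl (2R)-2-[(2S)-2-methoxy-2-phenylacetoxy]-2-[(2S,5R)-5-[(1S)-1-hydroxy-2-methoxy-2-oxoethyl]oxolan-2-yl]acetate | CO[C@@H](c1ccccc1)C(=O)O[C@@H](C(=O)OC)[C@@H]1CC[C@H]([C@H](O)C(=O)OC)O1
F3 | step 4 | methyl (2S)-2-[(2S)-2-methoxy-2-phenylacetoxy]-2-[(2R,5S)-5-[(1R)-1-hydroxy-2-methoxy-2-oxoethyl]oxolan-2-yl]acetate | O[C@@H](C(=O)OC)[C@@H]1CC[C@H]([C@H](OC(=O)[C@@H](OC)c2ccccc2)C(=O)OC)O1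
F4 | step 4 | methyl (2R)-2-[(2S)-2-methoxy-2-phenylacetoxy]-2-[(2S,5R)-5-[(1R)-1,2-dihydroxyethyl]oxolan-2-yl]acetate | CO[C@@H](c1ccccc1)C(=O)O[C@@H](C(=O)OC)[C@@H]1CC[C@H]([C@H](O)CO)O1
F5 | step 4 | methyl (2R)-2-[(2S)-2-methoxy-2-phenylacetoxy]-2-[(2S,5R)-5-[(1R)-1,2-bis(triethylsilyloxy)ethyl]oxolan-2-yl]acetate | CO[C@@H](c1ccccc1)C(=O)O[C@@H](C(=O)OC)[C@@H]1CC[C@H]([C@H](O[Si](CC)(CC)CC)CO[Si](CC)(CC)CC)O1
F6 | step 12 | (1S)-1-[(2S,5R)-5-[(1R)-1,2-bis(triethylsilyloxy)ethyl]oxolan-2-yl]ethyl 2-(diphenoxyphosphoryl)acetate | O=C(CP(=O)(Oc1ccccc1)Oc1ccccc1)O[C@@H](C)[C@@H]1CC[C@H]([C@H](O[Si](CC)(CC)CC)CO[Si](CC)(CC)CC)O1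
F7 | step 13 | (1S)-1-[(2S,5R)-5-[(1R)-2-hydroxy-1-(triethylsilyloxy)ethyl]oxolan-2-yl]ethyl (2Z)-3-(4-methoxyphenyl)prop-2-enoate | COc1ccc(/C=C\C(=O)O[C@@H](C)[C@@H]2CC[C@H]([C@H](O[Si](CC)(CC)CC)CO)O2)cc1
F0 | step 14 | none | none
A1 | alternative 1 | α-hydroxyallene: 10S carbinol between the C11 4-methoxybenzyl ether and the C7–C9 allene that carries the C5,C6-acetonide and the C4 tert-butyldiphenylsilyl ether | COc1ccc(CO[C@@H](C)[C@@H](O)C([H])=[C@@]=C([H])[C@@H]2OC(C)(C)O[C@@H]2CO[Si](c2ccccc2)(c2ccccc2)C(C)(C)C)cc1
A2 | alternative 1 | cis-2,5-disubstituted 2,5-dihydrofuran (C11 4-methoxybenzyl ether, C5,C6-acetonide, C4 tert-butyldiphenylsilyl ether) | COc1ccc(CO[C@@H](C)[C@@H]2C=C[C@H]([C@@H]3OC(C)(C)O[C@@H]3CO[Si](c3ccccc3)(c3ccccc3)C(C)(C)C)O2)cc1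
A3 | alternative 2 | C7-hydroxy C10-ketone, open form (C11 4-methoxybenzyl ether, C5,C6-acetonide, C4 pivalate) | COc1ccc(CO[C@@H](C)C(=O)CC[C@@H](O)[C@@H]2OC(C)(C)O[C@@H]2COC(=O)C(C)(C)C)cc1
A4 | alternative 2 | cis-2,5-disubstituted oxolane (C11 4-methoxybenzyl ether, C5,C6-acetonide, C4 pivalate) | COc1ccc(CO[C@@H](C)[C@@H]2CC[C@H]([C@@H]3OC(C)(C)O[C@@H]3COC(=O)C(C)(C)C)O2)cc1
A5 | alternative 3 | di(sec-allyl) ether linking C7 and C10, each bearing a vinyl group (C11 4-methoxybenzyl ether, C5,C6-acetonide, C4 tert-butyldimethylsilyl ether) | COc1ccc(CO[C@@H](C)[C@H](C=C)O[C@H](C=C)[C@@H]2OC(C)(C)O[C@@H]2CO[Si](C)(C)C(C)(C)C)cc1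
A6 | alternative 3 | cis-2,5-disubstituted 2,5-dihydrofuran (C11 4-methoxybenzyl ether, C5,C6-acetonide, C4 tert-butyldimethylsilyl ether) | COc1ccc(CO[C@@H](C)[C@@H]2C=C[C@H]([C@@H]3OC(C)(C)O[C@@H]3CO[Si](C)(C)C(C)(C)C)O2)cc1
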